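**Retrosynthetic overview**

1. 19 ⇐ 17: the cyclobutane is made last, by a ring-contracting 1,2-shift (C-10 from C-1 to C-11) in a 1-siloxy-2-aminonorbornene; the same event releases the C-1 ketone of the enone.
2. 17 ⇐ 14: one intramolecular Diels–Alder reaction of a 5,5-disubstituted 1-siloxycyclopentadiene with a tethered (E)-nitroalkene closes the six- and seven-membered rings together (bonds C-4–C-5 and C-1–C-11).
3. 14 ⇐ 11: esterification, then nitration of the terminal vinyl group; 11 ⇐ 8 by hydroxyl-directed anti reduction (C-9) and chelate-controlled methylation (C-10).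
4. 8 ⇐ 3-methylcyclopent-2-enone + β-lactone 5; 5 ⇐ 2,2-dimethylbut-3-enal + ketene (catalytic asymmetric [2+2], sets C-7, the only external source of chirality).
5. Ring order: cyclopentenone (bought, later consumed) → six- and seven-membered rings (step 8) → four-membered ring (step 10).

Numbering: C-1 to C-11 follow the longipinane skeleton of the target (C-1 ketone, C-2=C-3(Me), C-4 and C-11 the CH bridgeheads of the enone ring, C-5 the cyclobutane CH next to C-6 (CMe2), C-7 and C-9 the ester carbinols, C-8 the CH2 between them, C-10 the quaternary C–Me). Sen = 3-methylbut-2-enoyl.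

Assumption: the quinine-derived catalyst in step 2 is taken to give the (R)-lactone; if the sense proves opposite, O-trimethylsilylquinidine is used instead.

**Route**

Step 1
Reactants: 1 methyl 2,2-dimethylbut-3-enoate
Product: 2 2,2-dimethylbut-3-enal
Conditions: i-Bu2AlH (1.05 equiv), CH2Cl2, −78 °C; Rochelle salt work-up
Reagents that add atoms: none
Why: Partial ester reduction stops at the aldehyde because the neopentyl aluminium hemiacetal does not collapse at −78 °C; no stereocentre is formed.

Step 2
Reactants: 2 2,2-dimethylbut-3-enal; 3 acetyl chloride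
Product: 5 (R)-4-(2-methylbut-3-en-2-yl)oxetan-2-one, via ketene 4 (not isolated)
Conditions: i-Pr2NEt, O-trimethylsilylquinine (10 mol%), LiClO4, CH2Cl2/Et2O, −78 °C
Reagents that add atoms: none
Why: Catalytic asymmetric ketene–aldehyde [2+2] cycloaddition (Wynberg-type acyl halide–aldehyde cyclocondensation), in which the alkaloid-bound enolate adds to one face of the LiClO4-activated, non-enolisable aldehyde and closes to the β-lactone, setting C-7 as R.

Step 3
Reactants: 6 3-methylcyclopent-2-en-1-one; 5 (R)-4-(2-methylbut-3-en-2-yl)oxetan-2-one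
Product: 8 5-[(3R)-3-hydroxy-4,4-dimethylhex-5-enoyl]-3-methylcyclopent-2-en-1-one, via lithium dienolate 7 (not isolated)
Conditions: LiN(i-Pr)2, THF, −78 °C (2.2 equiv each of 6 and base); then 5, −78 to −40 °C; aq. NH4Cl, cold
Reagents that add atoms: none
Why: Claisen-type C-acylation in which the kinetic α′-enolate attacks the lactone carbonyl with acyl–oxygen cleavage and the acidic β-diketone is held as its lithium salt (hence two equivalents of enolate), leaving C-7 untouched and the ring carbon (future C-10) epimerisable.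

Step 4
Reactants: 8 5-[(3R)-3-hydroxy-4,4-dimethylhex-5-enoyl]-3-methylcyclopent-2-en-1-one
Product: 9 5-[(1R,3R)-1,3-dihydroxy-4,4-dimethylhex-5-en-1-yl]-3-methylcyclopent-2-en-1-one
Conditions: Me4NBH(OAc)3, MeCN/AcOH, −30 °C
Reagents that add atoms: none
Why: Evans–Saksena reduction, in which the C-7 hydroxyl binds the acetoxyborohydride and delivers hydride intramolecularly to the β-carbonyl only, giving the 1,3-anti diol (C-9 R) and leaving the ring enone alone.

Step 5
Reactants: 9 5-[(1R,3R)-1,3-dihydroxy-4,4-dimethylhex-5-en-1-yl]-3-methylcyclopent-2-en-1-one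
Product: 11 (5S)-5-[(1R,3R)-1,3-dihydroxy-4,4-dimethylhex-5-en-1-yl]-3,5-dimethylcyclopent-2-en-1-one, via trilithium alkoxide enolate 10 (not isolated)
Conditions: LiN(i-Pr)2 (3.3 equiv), THF/DMPU, −78 °C; MeI, −78 to −40 °C; aq. NH4Cl at −78 °C
Reagents that add atoms: iodomethane, CI
Why: Fráter–Seebach-type alkylation, in which the C-9 lithium alkoxide and the ring enolate form a six-membered chelate and MeI enters anti to the C-8 chain, setting the quaternary centre C-10 relative to C-9 (both ring epimers of 9 converge).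

Step 6
Reactants: 11 (5S)-5-[(1R,3R)-1,3-dihydroxy-4,4-dimethylhex-5-en-1-yl]-3,5-dimethylcyclopent-2-en-1-one; 12 3-methylbut-2-enoyl chloride
Product: 13 (1R,3R)-1-[(1S)-1,4-dimethyl-2-oxocyclopent-3-en-1-yl]-4,4-dimethylhex-5-ene-1,3-diyl bis(3-methylbut-2-enoate)
Conditions: 12 (3 equiv), pyridine, DMAP (cat.), CH2Cl2, 0 °C to rt
Reagents that add atoms: none
Why: DMAP-catalysed acylation of both hindered secondary alcohols, with pyridine as a weak base to avoid deconjugation through the vinylketene; the target's esters then serve as protecting groups and block retro-aldol cleavage at C-9/C-10.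

Step 7
Reactants: 13 (1R,3R)-1-[(1S)-1,4-dimethyl-2-oxocyclopent-3-en-1-yl]-4,4-dimethylhex-5-ene-1,3-diyl bis(3-methylbut-2-enoate)
Product: 14 (1R,3R,5E)-1-[(1S)-1,4-dimethyl-2-oxocyclopent-3-en-1-yl]-4,4-dimethyl-6-nitrohex-5-ene-1,3-diyl bis(3-methylbut-2-enoate)
Conditions: AgNO2, TEMPO (0.4 equiv), 4 Å sieves, ClCH2CH2Cl, air, 70 °C
Reagents that add atoms: silver nitrite, [Ag+].[O-]N=O
Why: Radical nitration–dehydrogenation, in which NO2 radical adds to the terminal CH2 and TEMPO removes the β-hydrogen to give the (E)-nitroalkene, while the electron-poor trisubstituted enoate and enone double bonds react more slowly with the electrophilic radical.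

Step 8
Reactants: 14 (1R,3R,5E)-1-[(1S)-1,4-dimethyl-2-oxocyclopent-3-en-1-yl]-4,4-dimethyl-6-nitrohex-5-ene-1,3-diyl bis(3-methylbut-2-enoate)
Product: 16 tricyclic endo-nitro silyl ether (Diels–Alder adduct; drawn out in the compound list), via silyl dienol ether 15 (not isolated)
Conditions: TBSOTf, Et3N, CH2Cl2, −78 to 0 °C; then PhMe, 60 °C
Reagents that add atoms: tert-butyldimethylsilyl trifluoromethanesulfonate, CC(C)(C)[Si](C)(C)OS(=O)(=O)C(F)(F)F
Why: Soft γ-enolisation gives the 1-siloxy-3-methylcyclopentadiene (C-10 is quaternary, so no 1,5-hydrogen shift can scramble it) and the tethered nitroalkene adds in an intramolecular Diels–Alder reaction that closes the six- and seven-membered rings at once, the nitro-bearing carbon bonding to the siloxy terminus (matched polarity), the tether forcing attack on its own diene face so that C-10 fixes C-1, C-4 and C-5, and the E geometry placing NO2 endo.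

Step 9
Reactants: 16 tricyclic endo-nitro silyl ether
Product: 17 tricyclic endo-amine silyl ether (16 with NH2 in place of NO2)
Conditions: Zn dust, 2 M HCl, EtOH, 0 °C to rt
Reagents that add atoms: none
Why: Dissolving-metal reduction of the secondary nitro group to the primary amine with retention at C-11, under which the conjugated esters, the trisubstituted alkene and the tertiary silyl ether are inert.

Step 10
Reactants: 17 tricyclic endo-amine silyl ether
Product: 19 CNP0105062.1 (target), via diazonium acetate 18 (not isolated)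
Conditions: NaNO2, AcOH/H2O, 0 °C to rt
Reagents that add atoms: none
Why: Proposed new method: diazotisation gives an endo diazonium whose C–N bond is antiperiplanar to the C-1–C-10 bond of the siloxy-bearing bridgehead, so loss of N2 is accompanied by 1,2-shift of C-10 from C-1 to C-11 (inversion at C-11, retention at C-10) and loss of the silyl group, a Tiffeneau–Demjanov-type semipinacol ring contraction (the known behaviour of 2-aminocycloalkanol derivatives) run here in the bornane-to-pinane direction and driven by formation of the C-1 carbonyl, which turns the bicyclo[2.2.1] unit into the cyclobutane-containing enone with C-4, C-5, C-10 and C-11 fixed by the ring constraints.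

**Compound list**

1 | methyl 2,2-dimethylbut-3-enoate | COC(=O)C(C)(C)C=C | starting material
2 | 2,2-dimethylbut-3-enal | O=CC(C)(C)C=C | intermediate
3 | acetyl chloride | CC(=O)Cl | starting material
4 | ketene (ethenone) | C=C=O | intermediate (not isolated)
5 | (R)-4-(2-methylbut-3-en-2-yl)oxetan-2-one | C=CC(C)(C)[C@H]1CC(=O)O1 | intermediate
6 | 3-methylcyclopent-2-en-1-one | CC1=CC(=O)CC1 | starting material
7 | lithium 4-methylcyclopenta-1,4-dien-1-olate (cross-conjugated α′-enolate of 6) | [Li+].[O-]C1=CCC(C)=C1 | intermediate (not isolated)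
8 | 5-[(3R)-3-hydroxy-4,4-dimethylhex-5-enoyl]-3-methylcyclopent-2-en-1-one (ring C-5 epimers and enol forms) | C=CC(C)(C)[C@H](O)CC(=O)C1CC(C)=CC1=O | intermediate
9 | 5-[(1R,3R)-1,3-dihydroxy-4,4-dimethylhex-5-en-1-yl]-3-methylcyclopent-2-en-1-one (ring C-5 epimers) | C=CC(C)(C)[C@H](O)C[C@@H](O)C1CC(C)=CC1=O | intermediate
10 | trilithium salt of 9 (two alkoxides and the ring α′-enolate) | [Li+].[Li+].[Li+].C=CC(C)(C)[C@H]([O-])C[C@@H]([O-])C1=C([O-])C=C(C)C1 | intermediate (not isolated)
11 | (5S)-5-[(1R,3R)-1,3-dihydroxy-4,4-dimethylhex-5-en-1-yl]-3,5-dimethylcyclopent-2-en-1-one | C=CC(C)(C)[C@H](O)C[C@@H](O)[C@]1(C)CC(C)=CC1=O | intermediate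
12 | 3-methylbut-2-enoyl chloride | CC(C)=CC(=O)Cl | starting material
13 | (1R,3R)-1-[(1S)-1,4-dimethyl-2-oxocyclopent-3-en-1-yl]-4,4-dimethylhex-5-ene-1,3-diyl bis(3-methylbut-2-enoate) | C=CC(C)(C)[C@H](OC(=O)C=C(C)C)C[C@@H](OC(=O)C=C(C)C)[C@]1(C)CC(C)=CC1=O | intermediate
14 | (1R,3R,5E)-1-[(1S)-1,4-dimethyl-2-oxocyclopent-3-en-1-yl]-4,4-dimethyl-6-nitrohex-5-ene-1,3-diyl bis(3-methylbut-2-enoate) | [O-][N+](=O)/C=C/C(C)(C)[C@H](OC(=O)C=C(C)C)C[C@@H](OC(=O)C=C(C)C)[C@]1(C)CC(C)=CC1=O | intermediate
15 | TBS dienol ether of 14 (1-siloxy-3,5-dimethylcyclopenta-1,3-diene; side chain and its stereocentres unchanged) | [O-][N+](=O)/C=C/C(C)(C)[C@H](OC(=O)C=C(C)C)C[C@@H](OC(=O)C=C(C)C)[C@]1(C)C=C(C)C=C1O[Si](C)(C)C(C)(C)C | intermediate (not isolated)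
16 | Diels–Alder adduct: 1-(TBSO)-5,7-dimethyl-2-endo-nitrobicyclo[2.2.1]hept-5-ene whose C-7 (on the side facing C-2/C-3) and C-3 (exo) are bridged by –CH(OSen)–CH2–CH(OSen)–CMe2– | CC(C)=CC(=O)O[C@@H]1C[C@@H](OC(=O)C=C(C)C)[C@@]2(C)[C@]3(O[Si](C)(C)C(C)(C)C)C=C(C)[C@H]2[C@@H]([C@H]3[N+](=O)[O-])C1(C)C | intermediate
17 | endo-amine: 16 with NH2 in place of NO2, same configuration | CC(C)=CC(=O)O[C@@H]1C[C@@H](OC(=O)C=C(C)C)[C@@]2(C)[C@]3(O[Si](C)(C)C(C)(C)C)C=C(C)[C@H]2[C@@H]([C@H]3N)C1(C)C | intermediate
18 | endo-diazonium acetate derived from 17 | CC(C)=CC(=O)O[C@@H]1C[C@@H](OC(=O)C=C(C)C)[C@@]2(C)[C@]3(O[Si](C)(C)C(C)(C)C)C=C(C)[C@H]2[C@@H]([C@H]3[N+]#N)C1(C)C.CC(=O)[O-] | intermediate (not isolated)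
19 | CNP0105062.1: (7R,9R)-7,9-bis(3-methylbut-2-enoyloxy)longipin-2-en-1-one | CC(C)=CC(=O)O[C@@H]1C[C@@H](OC(=O)C=C(C)C)[C@@]2(C)[C@@H]3C(=O)C=C(C)[C@H]2[C@@H]3C1(C)C | target

**Step count**

Total steps: 10. Longest linear sequence: 10 (1 → 19); compounds 3, 6 and 12 enter as bought.

**Three steps most likely to fail, each with a fallback**

Step 10 (ring contraction). The diazonium may be captured by solvent, eliminate, or rearrange differently before C-10 migrates. The fallback keeps the 1,2-shift but makes the cation from a halide, setting out from 13 and returning at 19. Oxidative cleavage of the terminal alkene (K2OsO4·2H2O, NaIO4, 2,6-lutidine; the electron-poor enoates are spared) gives the aldehyde (1R,3R)-1-[(1S)-1,4-dimethyl-2-oxocyclopent-3-en-1-yl]-4,4-dimethyl-5-oxopentane-1,3-diyl bis(3-methylbut-2-enoate) F4. Takai olefination (CrCl2, CHBr3, THF) gives the (E)-vinyl bromide analogue of 14, F5. TBSOTf/Et3N gives its silyl dienol ether F6 (not isolated), which is heated (PhMe, 150 °C, sealed tube) to the endo-bromo Diels–Alder adduct F7. AgBF4 in CH2Cl2 then abstracts bromide and the same antiperiplanar shift gives 19 directly.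

Step 8 (intramolecular Diels–Alder). The dienol ether may form with an exocyclic double bond, or the neopentyl dienophile carbon may be too hindered for the concerted addition. The fallback builds the same two bonds stepwise and ionically, setting out from 14 and returning at 16. LiN(SiMe3)2 (THF, −78 °C) deprotonates the ring CH2 (the only enolisable position), and the dienolate adds through its γ-carbon to the nitroalkene (intramolecular vinylogous Michael addition, closing the seven-membered ring). Protonation gives the bicyclic nitro enone F3. TBSOTf/Et3N then closes the C-1–C-11 bond by a silyl-triflate-promoted intramolecular nitro-aldol reaction onto the enone carbonyl, with the epimerisable nitro centre settling endo, away from the C-9 ester, to give 16.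

Step 5 (chelate-controlled methylation). The trianion may deprotonate at the γ-position, the product aldolate may undergo retro-aldol cleavage, or the selectivity may be low. The fallback gives up enolate stereocontrol and separates diastereomers instead, setting out from 8 and returning at 11. Compound 8 is C-methylated at its doubly activated ring carbon (K2CO3, MeI, acetone) to the quaternary hydroxy-diketone 5-[(3R)-3-hydroxy-4,4-dimethylhex-5-enoyl]-3,5-dimethylcyclopent-2-en-1-one F1 (both ring epimers). The same hydroxyl-directed anti reduction (Me4NBH(OAc)3, MeCN/AcOH, −30 °C) gives 11 together with its ring epimer (5R)-5-[(1R,3R)-1,3-dihydroxy-4,4-dimethylhex-5-en-1-yl]-3,5-dimethylcyclopent-2-en-1-one F2. The two are separated by chromatography, and 11 continues at step 6; half the material is lost.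

**Further compounds**

F1 | step 5 | 5-[(3R)-3-hydroxy-4,4-dimethylhex-5-enoyl]-3,5-dimethylcyclopent-2-en-1-one (both ring epimers) | C=CC(C)(C)[C@H](O)CC(=O)C1(C)CC(C)=CC1=O
F2 | step 5 | (5R)-5-[(1R,3R)-1,3-dihydroxy-4,4-dimethylhex-5-en-1-yl]-3,5-dimethylcyclopent-2-en-1-one | C=CC(C)(C)[C@H](O)C[C@@H](O)[C@@]1(C)CC(C)=CC1=O
F3 | step 8 | bicyclic nitro enone: cyclopentenone of 14 with its ring C-4 bonded to the former nitroalkene β-carbon (seven-membered ring closed, CH2NO2 side arm) | CC(C)=CC(=O)O[C@@H]1C[C@@H](OC(=O)C=C(C)C)[C@@]2(C)C(=O)C=C(C)[C@H]2[C@@H](C[N+](=O)[O-])C1(C)C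
F4 | step 10 | (1R,3R)-1-[(1S)-1,4-dimethyl-2-oxocyclopent-3-en-1-yl]-4,4-dimethyl-5-oxopentane-1,3-diyl bis(3-methylbut-2-enoate) | O=CC(C)(C)[C@H](OC(=O)C=C(C)C)C[C@@H](OC(=O)C=C(C)C)[C@]1(C)CC(C)=CC1=O
F5 | step 10 | (1R,3R,5E)-6-bromo-1-[(1S)-1,4-dimethyl-2-oxocyclopent-3-en-1-yl]-4,4-dimethylhex-5-ene-1,3-diyl bis(3-methylbut-2-enoate) | Br/C=C/C(C)(C)[C@H](OC(=O)C=C(C)C)C[C@@H](OC(=O)C=C(C)C)[C@]1(C)CC(C)=CC1=O
F6 | step 10 | TBS dienol ether of F5 (1-siloxy-3,5-dimethylcyclopenta-1,3-diene) | Br/C=C/C(C)(C)[C@H](OC(=O)C=C(C)C)C[C@@H](OC(=O)C=C(C)C)[C@]1(C)C=C(C)C=C1O[Si](C)(C)C(C)(C)C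
F7 | step 10 | endo-bromo Diels–Alder adduct (16 with Br in place of NO2) | CC(C)=CC(=O)O[C@@H]1C[C@@H](OC(=O)C=C(C)C)[C@@]2(C)[C@]3(O[Si](C)(C)C(C)(C)C)C=C(C)[C@H]2[C@@H]([C@H]3Br)C1(C)C
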